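The numbers come from no measurement; the result is computed.

Whatever the flasks did, one sum held once their charges were in: [incoming ligand] + [leaving ligand] + [side product] stayed at 0.638 M, since each exchange trades one ligand for the other and each side product removes one leaving ligand. This is the note I left for the bench.

common to all: leaving ligand 0.440 M; time 25 min
- alpha: starting complex 0.22 M; incoming ligand 0.198 M (fed, over 20 min); all else is in the flask from the start; the feed brings no volume worth counting
- zeta: starting complex 0.22 M; incoming ligand 0.198 M; everything together at the start
- gamma: starting complex 0.22 M (fed, over 20 min); incoming ligand 0.198 M; all else is in the flask from the start; the feed brings no volume worth counting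

    leaving ligand + starting complex → side product (k1 = 0.051 L mol⁻¹ s⁻¹)
    complex with one exchanged + incoming ligand ⇌ leaving ligand + complex with two exchanged (K2 = 3.0, k2 = 0.39 L mol⁻¹ s⁻¹)
    starting complex ⇌ dormant form (K3 = 1.5, k3 = 0.013 s⁻¹)
    complex with two exchanged + incoming ligand ⇌ leaving ligand + complex with three exchanged (K4 = 1.7, k4 = 0.70 L mol⁻¹ s⁻¹)
    starting complex + incoming ligand ⇌ leaving ligand + complex with one exchanged (K5 = 0.58, k5 = 0.59 L mol⁻¹ s⁻¹)
    complex with three exchanged + incoming ligand ⇌ leaving ligand + complex with four exchanged (K6 = 1.8, k6 = 0.18 L mol⁻¹ s⁻¹)

1. the flask with the highest share of complex with two exchanged in complex with two exchanged plus complex with three exchanged ("all alike" if they lie within 1.5 percentage points) (alpha / zeta / gamma / all alike)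
2. share of complex with two exchanged in complex with two exchanged plus complex with three exchanged at the end, alpha
3. share of complex with two exchanged in complex with two exchanged plus complex with three exchanged at the end, zeta
4. share of complex with two exchanged in complex with two exchanged plus complex with three exchanged at the end, gamma

The forward half-life of complex with two exchanged at the charged [incoming ligand] was 0.0834 min, far shorter than 25 min. So I took that exchange as balanced. With ρ = [incoming ligand]/[leaving ligand], the share is then one over one plus 1.7·ρ. Once side product has taken the metal, [leaving ligand] is the charge minus 0.22 M, and I called the result the drained share, 39.5%.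

I held ρ at 0.600, its value with 0.110 M of side product formed. The balanced forms then held one part of starting complex in 4.80 parts of metal. That gave the metal pool a pseudo-first-order drain of 0.210 min⁻¹.

Integrated for zeta, this left 0.525% of the pool at the end, so I wrote 39.5% for alpha and 39.5% for zeta. Integrated through gamma's feed and the wait after it, the drain left 8.19%. Each metal in that pool carried 1.31 exchanged ligands on average, which held back 0.0235 M of incoming ligand. Gamma's ρ was therefore 0.667, and its share 46.9%. I expected gamma to stand highest.

The forecast gave 41% for alpha, 41.5% for zeta and 48% for gamma, and chose gamma, saying that “gamma's late-fed metal is still draining”.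

The flasks gave 40.8% for alpha, 41.9% for zeta and 47.4% for gamma, so gamma stood highest.

In gamma, the side-product step ran behind the feed: side product stood at 47.8% after 12.5 min and 91.2% after 25.0 min, while [leaving ligand] fell to 60.6% of its charge. In alpha, side product had already reached 95.6% after 12.5 min. After 250 min, alpha read 38.9% and gamma 38.9%, against the drained share of 39.5%. A neighbour of alpha charged with 0.75 M of leaving ligand has a drained share of 61.2%, and it read 60.2%.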